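**Retrosynthetic overview**
- Ring C last: the 3',5'-dimethoxycyclohexa-2',5'-dien-4'-one is cut at C5–C6' and C2'=C3' (Michael addition of a C5 aldehyde to 1,3-dimethoxybut-3-en-2-one, aldol condensation, Saegusa dehydrogenation); C9–OBz comes from a C9 ketone, which also allows C8 to be equilibrated.
- Ring B rests on one feature: C5 (spiro) and C9 sit on the neighbouring ring A carbons C4a and C9a, so an oxygen bridge between them is a phthalide, and after methylenation C6=C5–O–C9–C8=C7 is an allyl vinyl ether. A [3,3] shift forms C6–C7, breaks O–C9 and gives the benzocycloheptenone with C5=O, C8=C9 and C7 set from C9.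
- The phthalide comes from CO and an (R)-configured o-bromoaryl allylic alcohol, made from 2-bromo-3,4,5-trimethoxybenzaldehyde and a butenyllithium, then resolved by Sharpless kinetic resolution.
- Ring order: ring A (bought), temporary five-membered oxacycle (step 3), ring B (step 5), ring C (steps 16–17).

Key step: step 5

Remark on locants: ring A is C1–C4, ring B is C4a, C5 (spiro), C6, C7, C8, C9, C9a, and ring C is C1' (= C5) to C6' with the carbonyl at C4'.
Remark on the chemistry: C5 in 11–19 (and C5/C5' in 24–26) is carried as an epimer mixture, written without descriptor, because these centres end up sp2 or non-stereogenic in the target; (E)-2-bromobut-2-ene (methyl groups cis) is assumed to be bought as the single isomer.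

**Route**

Step 1
Reactants: 1 2-bromo-3,4,5-trimethoxybenzaldehyde; 2 (E)-2-bromobut-2-ene
Product: 4 rac-(E)-1-(2-bromo-3,4,5-trimethoxyphenyl)-2-methylbut-2-en-1-ol, via (Z)-but-2-en-2-yllithium 3 (not isolated)
Conditions: 2, t-BuLi (2.0 equiv), THF/Et2O, −78 °C; then 1, −78 °C; aq. NH4Cl
Reagents that add atoms: none
Why: Bromine–lithium exchange on the alkenyl bromide is stereoretentive at −78 °C and the alkenyllithium adds 1,2 to the non-enolisable aldehyde faster than it exchanges with the aryl bromide (organolithium carbonyl addition), giving the racemic carbinol with the (E)-alkene intact.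

Step 2
Reactants: 4 rac-(E)-1-(2-bromo-3,4,5-trimethoxyphenyl)-2-methylbut-2-en-1-ol
Product: 5 (R,E)-1-(2-bromo-3,4,5-trimethoxyphenyl)-2-methylbut-2-en-1-ol
Conditions: Ti(OiPr)4 (1.0 equiv), D-(−)-diisopropyl tartrate (1.2 equiv), t-BuOOH (0.6 equiv), 4 Å MS, CH2Cl2, −20 °C, stopped just past half conversion
Reagents that add atoms: none
Why: Sharpless kinetic resolution of a secondary allylic alcohol with an (E)-trisubstituted alkene: with the D-(−)-tartrate the (S)-carbinol should be epoxidised much faster, so the (R)-alcohol (the future C9 centre) is recovered in high enantiomeric purity.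

Step 3
Reactants: 5 (R,E)-1-(2-bromo-3,4,5-trimethoxyphenyl)-2-methylbut-2-en-1-ol; 6 carbon monoxide
Product: 7 (R)-3-[(E)-but-2-en-2-yl]-5,6,7-trimethoxyisobenzofuran-1(3H)-one
Conditions: CO (1 atm), Pd(OAc)2 (5 mol %), Xantphos (6 mol %), Et3N, toluene, 95 °C
Reagents that add atoms: none
Why: Palladium-catalysed carbonylative lactonisation (oxidative addition to C–Br, CO insertion, capture of the acylpalladium by the neighbouring hydroxyl) closes the five-membered lactone without touching the C–O bond of the stereocentre, and the amine base is too weak to deprotonate C3.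

Step 4
Reactants: 7 (R)-3-[(E)-but-2-en-2-yl]-5,6,7-trimethoxyisobenzofuran-1(3H)-one
Product: 8 (R)-3-[(E)-but-2-en-2-yl]-5,6,7-trimethoxy-1-methylidene-1,3-dihydroisobenzofuran
Conditions: Cp2TiMe2 (2.5 equiv), toluene/THF, 65 °C, dark; filtration through basic alumina
Reagents that add atoms: dimethyltitanocene Cp2TiMe2, C[Ti](C)(C1C=CC=C1)C1C=CC=C1
Why: Petasis methylenation of the lactone carbonyl through Cp2Ti=CH2 gives the exocyclic enol ether under neutral conditions, so the C3 stereocentre and the (E)-alkene should be untouched.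

Step 5
Reactants: 8 (R)-3-[(E)-but-2-en-2-yl]-5,6,7-trimethoxy-1-methylidene-1,3-dihydroisobenzofuran
Product: 9 (R)-2,3,4-trimethoxy-7,8-dimethyl-6,7-dihydro-5H-benzo[7]annulen-5-one
Conditions: degassed o-xylene, Et3N (5 mol %), base-washed sealed tube, 130–150 °C
Reagents that add atoms: none
Why: Concerted suprafacial [3,3]-sigmatropic (Claisen) shift of the allyl vinyl ether C6=C5–O–C9–C8=C7 locked in the five-membered oxacycle: C6–C7 forms as the benzylic and allylic O–C9 bond breaks, and the enol ether becomes the C5 aryl ketone, which makes the step irreversible. The closest known reaction is the thermal Claisen ring expansion of 2-methylene-5-vinyltetrahydrofurans to cyclohept-4-enones and of the six-membered homologues to cyclooctenones. Ring B closes as a seven-membered carbocycle by ring expansion through a bridged, bicyclo[3.2.1]-type transition state in which the arene bond C4a–C9a stays as the two-atom bridge, so no end-to-end cyclisation is involved. The new stereocentre C7 is controlled by the C9 stereocentre together with the (E)-geometry of the butenyl group: the ring forces C9a to the inside of the allyl unit (cis C8=C9), the C7 methyl lies outside, and bond making and breaking occur on the same face, so (R)-C9 should give (R)-C7. The step needs the concerted path to win over ionisation of the O–C9 bond (a [1,3] shift that would scramble C7) and over tautomerisation of the enol ether; the non-polar solvent, the amine buffer and acid-free glass are chosen for this.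

Step 6
Reactants: 9 (R)-2,3,4-trimethoxy-7,8-dimethyl-6,7-dihydro-5H-benzo[7]annulen-5-one
Product: 10 (R)-2,3,4-trimethoxy-7,8-dimethyl-5-methylidene-6,7-dihydro-5H-benzo[7]annulene
Conditions: Ph3PCH3Br, KOtBu, THF, 0 → 65 °C
Reagents that add atoms: methyltriphenylphosphonium bromide, C[P+](c1ccccc1)(c1ccccc1)c1ccccc1.[Br-]
Why: Wittig methylenation of the aryl ketone, which the C4 methoxy group twists out of conjugation so that it behaves like a dialkyl ketone; C7 is β to the carbonyl and cannot epimerise.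

Step 7
Reactants: 10 (R)-2,3,4-trimethoxy-7,8-dimethyl-5-methylidene-6,7-dihydro-5H-benzo[7]annulene
Product: 11 [(7R,8R,9S)-9-hydroxy-2,3,4-trimethoxy-7,8-dimethyl-6,7,8,9-tetrahydro-5H-benzo[7]annulen-5-yl]methanol (C5 epimers)
Conditions: BH3·THF (3 equiv), THF, 0 °C → rt; then NaOH, H2O2, 0 °C → rt
Reagents that add atoms: hydrogen peroxide, OO
Why: Hydroboration–oxidation places boron on the terminal carbon of the exocyclic alkene and on the less substituted benzylic C9 of the trisubstituted C8=C9 (syn addition, expected anti to the pseudoaxial C7 methyl); the C8 and C9 configurations formed here are both reset in steps 9–11, so only the regiochemistry matters.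

Step 8
Reactants: 11 [(7R,8R,9S)-9-hydroxy-2,3,4-trimethoxy-7,8-dimethyl-6,7,8,9-tetrahydro-5H-benzo[7]annulen-5-yl]methanol (C5 epimers)
Product: 12 (7R,8R,9S)-5-[(tert-butyldimethylsilyloxy)methyl]-2,3,4-trimethoxy-7,8-dimethyl-6,7,8,9-tetrahydro-5H-benzo[7]annulen-9-ol
Conditions: TBSCl (1.05 equiv), imidazole, CH2Cl2, 0 °C
Reagents that add atoms: tert-butyldimethylsilyl chloride, CC(C)(C)[Si](C)(C)Cl
Why: Silylation of the primary alcohol is much faster than that of the hindered secondary benzylic alcohol flanked by the C8 methyl.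

Step 9
Reactants: 12 (7R,8R,9S)-5-[(tert-butyldimethylsilyloxy)methyl]-2,3,4-trimethoxy-7,8-dimethyl-6,7,8,9-tetrahydro-5H-benzo[7]annulen-9-ol
Product: 13 (7R,8R)-5-[(tert-butyldimethylsilyloxy)methyl]-2,3,4-trimethoxy-7,8-dimethyl-5,6,7,8-tetrahydro-9H-benzo[7]annulen-9-one (7,8-cis)
Conditions: Dess–Martin periodinane, CH2Cl2, rt
Reagents that add atoms: none
Why: Dess–Martin oxidation of the secondary benzylic alcohol gives the aryl ketone; the silyl ether and the electron-rich arene are inert.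

Step 10
Reactants: 13 (7R,8R)-5-[(tert-butyldimethylsilyloxy)methyl]-2,3,4-trimethoxy-7,8-dimethyl-5,6,7,8-tetrahydro-9H-benzo[7]annulen-9-one (7,8-cis)
Product: 14 (7R,8S)-5-[(tert-butyldimethylsilyloxy)methyl]-2,3,4-trimethoxy-7,8-dimethyl-5,6,7,8-tetrahydro-9H-benzo[7]annulen-9-one (7,8-trans)
Conditions: NaOMe (0.2 equiv), MeOH/THF, rt; cis isomer recycled
Reagents that add atoms: none
Why: Reversible enolisation next to the aryl ketone equilibrates C8, and the trans-7,8-dimethyl isomer, with both methyl groups pseudo-equatorial, should be the favoured one (thermodynamic epimerisation).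

Step 11
Reactants: 14 (7R,8S)-5-[(tert-butyldimethylsilyloxy)methyl]-2,3,4-trimethoxy-7,8-dimethyl-5,6,7,8-tetrahydro-9H-benzo[7]annulen-9-one (7,8-trans)
Product: 15 (7R,8S,9R)-5-[(tert-butyldimethylsilyloxy)methyl]-2,3,4-trimethoxy-7,8-dimethyl-6,7,8,9-tetrahydro-5H-benzo[7]annulen-9-ol
Conditions: (S)-1-methyl-3,3-diphenyltetrahydro-1H,3H-pyrrolo[1,2-c][1,3,2]oxazaborole ((S)-Me-CBS, 0.3 equiv), BH3·SMe2, THF, −20 °C; then MeOH
Reagents that add atoms: none
Why: Corey–Bakshi–Shibata reduction under catalyst control with the aryl ring as the large group: the (S)-catalyst should give the (R)-carbinol (same sense as acetophenone to (R)-1-phenylethanol), which is also the equatorial alcohol trans to the C8 methyl.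

Step 12
Reactants: 15 (7R,8S,9R)-5-[(tert-butyldimethylsilyloxy)methyl]-2,3,4-trimethoxy-7,8-dimethyl-6,7,8,9-tetrahydro-5H-benzo[7]annulen-9-ol; 16 benzoyl chloride
Product: 17 (7R,8S,9R)-5-[(tert-butyldimethylsilyloxy)methyl]-2,3,4-trimethoxy-7,8-dimethyl-6,7,8,9-tetrahydro-5H-benzo[7]annulen-9-yl benzoate
Conditions: Et3N, DMAP (cat.), CH2Cl2, 0 °C → rt
Reagents that add atoms: none
Why: DMAP-catalysed acylation of the secondary alcohol proceeds at oxygen with retention at C9.

Step 13
Reactants: 17 (7R,8S,9R)-5-[(tert-butyldimethylsilyloxy)methyl]-2,3,4-trimethoxy-7,8-dimethyl-6,7,8,9-tetrahydro-5H-benzo[7]annulen-9-yl benzoate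
Product: 18 (7R,8S,9R)-5-(hydroxymethyl)-2,3,4-trimethoxy-7,8-dimethyl-6,7,8,9-tetrahydro-5H-benzo[7]annulen-9-yl benzoate
Conditions: HF·pyridine, pyridine, THF, 0 °C → rt
Reagents that add atoms: none
Why: Buffered fluoride cleaves the primary silyl ether while the benzoate stays in place, and the non-basic medium avoids acyl migration.

Step 14
Reactants: 18 (7R,8S,9R)-5-(hydroxymethyl)-2,3,4-trimethoxy-7,8-dimethyl-6,7,8,9-tetrahydro-5H-benzo[7]annulen-9-yl benzoate
Product: 19 (7R,8S,9R)-5-formyl-2,3,4-trimethoxy-7,8-dimethyl-6,7,8,9-tetrahydro-5H-benzo[7]annulen-9-yl benzoate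
Conditions: Dess–Martin periodinane, CH2Cl2, 0 °C → rt; used directly
Reagents that add atoms: none
Why: Dess–Martin oxidation gives the α-aryl aldehyde under non-basic conditions; epimerisation at C5 is of no consequence.

Step 15
Reactants: 20 methoxyethene; 21 N,2-dimethoxy-N-methylacetamide
Product: 23 1,3-dimethoxybut-3-en-2-one, via (1-methoxyethenyl)lithium 22 (not isolated)
Conditions: 20, t-BuLi, THF, −78 → 0 °C; then 21, −78 → 0 °C; aq. NH4Cl
Reagents that add atoms: none
Why: α-Lithiation of the vinyl ether followed by acylation with the Weinreb amide, whose chelated tetrahedral adduct prevents over-addition (Weinreb ketone synthesis).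

Step 16
Reactants: 19 (7R,8S,9R)-5-formyl-2,3,4-trimethoxy-7,8-dimethyl-6,7,8,9-tetrahydro-5H-benzo[7]annulen-9-yl benzoate; 23 1,3-dimethoxybut-3-en-2-one
Product: 25 (7R,8S,9R)-2,3,3',4,5'-pentamethoxy-7,8-dimethyl-4'-oxo-6,7,8,9-tetrahydrospiro[benzo[7]annulene-5,1'-cyclohex[2]en]-9-yl benzoate, via Michael adduct keto aldehyde 24 (not isolated)
Conditions: 23 (3 equiv), DBU (0.3 equiv), THF, 0 °C → rt; then pyrrolidine (0.3 equiv), AcOH (0.3 equiv), 50 °C
Reagents that add atoms: none
Why: Robinson-type spiroannulation: the aryl-stabilised aldehyde enolate adds to the unsubstituted CH2 terminus of the enone to set the quaternary C5, and aldol condensation of the CH2OMe carbon with the aldehyde closes ring C (only this enolisation gives a six-membered ring); the benzoate tolerates the amine bases, and the C5/C5' mixtures converge in step 17.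

Step 17
Reactants: 25 (7R,8S,9R)-2,3,3',4,5'-pentamethoxy-7,8-dimethyl-4'-oxo-6,7,8,9-tetrahydrospiro[benzo[7]annulene-5,1'-cyclohex[2]en]-9-yl benzoate
Product: 27 (7R,8S,9R)-2,3,3',4,5'-pentamethoxy-7,8-dimethyl-4'-oxo-6,7,8,9-tetrahydrospiro[benzo[7]annulene-5,1'-cyclohexa[2,5]dien]-9-yl benzoate (CNP0201356.1), via trimethylsilyl dienol ether 26 (not isolated)
Conditions: LiN(SiMe3)2, Me3SiCl, THF, −78 °C; then Pd(OAc)2 (1.1 equiv), MeCN, rt
Reagents that add atoms: none
Why: Saegusa–Ito dehydrogenation: C5'–H is the only enolisable position, and palladation of the silyl dienol ether followed by β-hydride elimination from C6' should give the cross-conjugated dienone, which makes ring C mirror-symmetric and C5 non-stereogenic.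

**Compound list**
1 | 2-bromo-3,4,5-trimethoxybenzaldehyde | COc1cc(C=O)c(Br)c(OC)c1OC | starting material
2 | (E)-2-bromobut-2-ene | C/C=C(\C)Br | starting material
3 | (Z)-but-2-en-2-yllithium | C/C=C(\C)[Li] | intermediate
4 | rac-(E)-1-(2-bromo-3,4,5-trimethoxyphenyl)-2-methylbut-2-en-1-ol | C/C=C(\C)C(O)c1cc(OC)c(OC)c(OC)c1Br | intermediate
5 | (R,E)-1-(2-bromo-3,4,5-trimethoxyphenyl)-2-methylbut-2-en-1-ol | C/C=C(\C)[C@@H](O)c1cc(OC)c(OC)c(OC)c1Br | intermediate
6 | carbon monoxide | [C-]#[O+] | starting material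
7 | (R)-3-[(E)-but-2-en-2-yl]-5,6,7-trimethoxyisobenzofuran-1(3H)-one | O=C1O[C@H](/C(C)=C/C)c2cc(OC)c(OC)c(OC)c12 | intermediate
8 | (R)-3-[(E)-but-2-en-2-yl]-5,6,7-trimethoxy-1-methylidene-1,3-dihydroisobenzofuran | C=C1O[C@H](/C(C)=C/C)c2cc(OC)c(OC)c(OC)c12 | intermediate
9 | (R)-2,3,4-trimethoxy-7,8-dimethyl-6,7-dihydro-5H-benzo[7]annulen-5-one | O=C1C[C@@H](C)C(C)=Cc2cc(OC)c(OC)c(OC)c12 | intermediate
10 | (R)-2,3,4-trimethoxy-7,8-dimethyl-5-methylidene-6,7-dihydro-5H-benzo[7]annulene | C=C1C[C@@H](C)C(C)=Cc2cc(OC)c(OC)c(OC)c12 | intermediate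
11 | [(7R,8R,9S)-9-hydroxy-2,3,4-trimethoxy-7,8-dimethyl-6,7,8,9-tetrahydro-5H-benzo[7]annulen-5-yl]methanol (C5 epimers) | OCC1C[C@@H](C)[C@@H](C)[C@H](O)c2cc(OC)c(OC)c(OC)c12 | intermediate
12 | (7R,8R,9S)-5-[(tert-butyldimethylsilyloxy)methyl]-2,3,4-trimethoxy-7,8-dimethyl-6,7,8,9-tetrahydro-5H-benzo[7]annulen-9-ol | CC(C)(C)[Si](C)(C)OCC1C[C@@H](C)[C@@H](C)[C@H](O)c2cc(OC)c(OC)c(OC)c12 | intermediate
13 | (7R,8R)-5-[(tert-butyldimethylsilyloxy)methyl]-2,3,4-trimethoxy-7,8-dimethyl-5,6,7,8-tetrahydro-9H-benzo[7]annulen-9-one (7,8-cis) | CC(C)(C)[Si](C)(C)OCC1C[C@@H](C)[C@@H](C)C(=O)c2cc(OC)c(OC)c(OC)c12 | intermediate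
14 | (7R,8S)-5-[(tert-butyldimethylsilyloxy)methyl]-2,3,4-trimethoxy-7,8-dimethyl-5,6,7,8-tetrahydro-9H-benzo[7]annulen-9-one (7,8-trans) | CC(C)(C)[Si](C)(C)OCC1C[C@@H](C)[C@H](C)C(=O)c2cc(OC)c(OC)c(OC)c12 | intermediate
15 | (7R,8S,9R)-5-[(tert-butyldimethylsilyloxy)methyl]-2,3,4-trimethoxy-7,8-dimethyl-6,7,8,9-tetrahydro-5H-benzo[7]annulen-9-ol | CC(C)(C)[Si](C)(C)OCC1C[C@@H](C)[C@H](C)[C@@H](O)c2cc(OC)c(OC)c(OC)c12 | intermediate
16 | benzoyl chloride | O=C(Cl)c1ccccc1 | starting material
17 | (7R,8S,9R)-5-[(tert-butyldimethylsilyloxy)methyl]-2,3,4-trimethoxy-7,8-dimethyl-6,7,8,9-tetrahydro-5H-benzo[7]annulen-9-yl benzoate | CC(C)(C)[Si](C)(C)OCC1C[C@@H](C)[C@H](C)[C@@H](OC(=O)c3ccccc3)c2cc(OC)c(OC)c(OC)c12 | intermediate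
18 | (7R,8S,9R)-5-(hydroxymethyl)-2,3,4-trimethoxy-7,8-dimethyl-6,7,8,9-tetrahydro-5H-benzo[7]annulen-9-yl benzoate | OCC1C[C@@H](C)[C@H](C)[C@@H](OC(=O)c3ccccc3)c2cc(OC)c(OC)c(OC)c12 | intermediate
19 | (7R,8S,9R)-5-formyl-2,3,4-trimethoxy-7,8-dimethyl-6,7,8,9-tetrahydro-5H-benzo[7]annulen-9-yl benzoate | O=CC1C[C@@H](C)[C@H](C)[C@@H](OC(=O)c3ccccc3)c2cc(OC)c(OC)c(OC)c12 | intermediate
20 | methoxyethene (methyl vinyl ether) | C=COC | starting material
21 | N,2-dimethoxy-N-methylacetamide | COCC(=O)N(C)OC | starting material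
22 | (1-methoxyethenyl)lithium | [Li]C(=C)OC | intermediate
23 | 1,3-dimethoxybut-3-en-2-one | COCC(=O)C(=C)OC | intermediate
24 | (7R,8S,9R)-5-(2,4-dimethoxy-3-oxobutyl)-5-formyl-2,3,4-trimethoxy-7,8-dimethyl-6,7,8,9-tetrahydro-5H-benzo[7]annulen-9-yl benzoate | O=CC1(CC(OC)C(=O)COC)C[C@@H](C)[C@H](C)[C@@H](OC(=O)c3ccccc3)c2cc(OC)c(OC)c(OC)c12 | intermediate
25 | (7R,8S,9R)-2,3,3',4,5'-pentamethoxy-7,8-dimethyl-4'-oxo-6,7,8,9-tetrahydrospiro[benzo[7]annulene-5,1'-cyclohex[2]en]-9-yl benzoate | COC1=CC2(CC(OC)C1=O)C[C@@H](C)[C@H](C)[C@@H](OC(=O)c1ccccc1)c1cc(OC)c(OC)c(OC)c12 | intermediate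
26 | (7R,8S,9R)-2,3,3',4,5'-pentamethoxy-7,8-dimethyl-4'-(trimethylsilyloxy)-6,7,8,9-tetrahydrospiro[benzo[7]annulene-5,1'-cyclohexa[2,4]dien]-9-yl benzoate | COC1=CC2(CC(OC)=C1O[Si](C)(C)C)C[C@@H](C)[C@H](C)[C@@H](OC(=O)c1ccccc1)c1cc(OC)c(OC)c(OC)c12 | intermediate
27 | (7R,8S,9R)-2,3,3',4,5'-pentamethoxy-7,8-dimethyl-4'-oxo-6,7,8,9-tetrahydrospiro[benzo[7]annulene-5,1'-cyclohexa[2,5]dien]-9-yl benzoate (CNP0201356.1) | COC1=CC2(C=C(OC)C1=O)C[C@@H](C)[C@H](C)[C@@H](OC(=O)c1ccccc1)c1cc(OC)c(OC)c(OC)c12 | target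

**Step count**
Total steps: 17. Longest linear sequence: 16 (steps 1–14, 16, 17); step 15 makes the annulation partner.

**Steps most likely to fail**

1. Step 5. The planar benzo-fused oxacycle holds the vinyl ether anti to C9, so the bridged transition state is strained. Ionisation of the benzylic–allylic O–C9 bond may then outrun the concerted shift, giving a [1,3] recombination and loss of chirality transfer, or the enol ether may tautomerise before it rearranges. Fallback from 1, returning at 9, closes ring B by metathesis instead. Wittig methylenation of 1 (Ph3PCH3Br, KOtBu) gives 2-bromo-1-ethenyl-3,4,5-trimethoxybenzene F1. Separately, (S)-4-phenyloxazolidin-2-one is acylated (n-BuLi, (E)-but-2-enoyl chloride) to (S)-3-[(E)-but-2-enoyl]-4-phenyloxazolidin-2-one F2. Copper-mediated conjugate addition of isopropenylmagnesium bromide (CuBr·SMe2, THF, −40 °C), anti to the phenyl group of the chelated imide, should give (S)-3-[(R)-3,4-dimethylpent-4-enoyl]-4-phenyloxazolidin-2-one F3. Transamidation (MeNHOMe·HCl, AlMe3) gives (R)-N-methoxy-N,3,4-trimethylpent-4-enamide F4. Bromine–lithium exchange on F1 (n-BuLi, −78 °C) and acylation with F4 gives (R)-1-(6-ethenyl-2,3,4-trimethoxyphenyl)-3,4-dimethylpent-4-en-1-one F5. Ring-closing metathesis with the second-generation Grubbs catalyst (toluene, 80 °C) then forms the C8=C9 bond and delivers 9.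

2. Step 16. The α-methoxy group lowers the electrophilicity of the enone, so conjugate addition to form the hindered quaternary C5 may be slow, while the acceptor oligomerises and the aldehyde enolate is lost to air oxidation. Fallback from 19, returning at 27, uses a plain vinyl ketone and adds the second oxygen afterwards. Amide 21 and vinylmagnesium bromide give 1-methoxybut-3-en-2-one F6. Annulation of 19 with F6 under the step 16 conditions gives (7R,8S,9R)-2,3,3',4-tetramethoxy-7,8-dimethyl-4'-oxo-6,7,8,9-tetrahydrospiro[benzo[7]annulene-5,1'-cyclohex[2]en]-9-yl benzoate F7. Enolate hydroxylation at C5' (LiN(SiMe3)2, −78 °C; 3-phenyl-2-(phenylsulfonyl)oxaziridine) gives the 5'-hydroxy ketone F8. Dess–Martin oxidation gives the diosphenol (7R,8S,9R)-5'-hydroxy-2,3,3',4-tetramethoxy-7,8-dimethyl-4'-oxo-6,7,8,9-tetrahydrospiro[benzo[7]annulene-5,1'-cyclohexa[2,5]dien]-9-yl benzoate F9. O-Methylation (Me2SO4, K2CO3, acetone) gives 27.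

3. Step 11. Facial selectivity may be poor if the intrinsic bias of the seven-membered ring opposes the catalyst. Fallback from 14, returning at 17, uses substrate control followed by inversion. LiBH(s-Bu)3 (THF, −78 °C) should deliver hydride anti to the C8 methyl to give (7R,8S,9S)-5-[(tert-butyldimethylsilyloxy)methyl]-2,3,4-trimethoxy-7,8-dimethyl-6,7,8,9-tetrahydro-5H-benzo[7]annulen-9-ol F10. Mitsunobu esterification with benzoic acid (PPh3, diisopropyl azodicarboxylate, toluene, 0 °C) inverts C9 and gives 17.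

Further compounds
F1 | step 5 | 2-bromo-1-ethenyl-3,4,5-trimethoxybenzene | C=Cc1cc(OC)c(OC)c(OC)c1Br
F2 | step 5 | (S)-3-[(E)-but-2-enoyl]-4-phenyloxazolidin-2-one | C/C=C/C(=O)N1C(=O)OC[C@@H]1c1ccccc1
F3 | step 5 | (S)-3-[(R)-3,4-dimethylpent-4-enoyl]-4-phenyloxazolidin-2-one | O=C(C[C@@H](C)C(C)=C)N1C(=O)OC[C@@H]1c1ccccc1
F4 | step 5 | (R)-N-methoxy-N,3,4-trimethylpent-4-enamide | CON(C)C(=O)C[C@@H](C)C(C)=C
F5 | step 5 | (R)-1-(6-ethenyl-2,3,4-trimethoxyphenyl)-3,4-dimethylpent-4-en-1-one | C=Cc1cc(OC)c(OC)c(OC)c1C(=O)C[C@@H](C)C(C)=C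
F6 | step 16 | 1-methoxybut-3-en-2-one | COCC(=O)C=C
F7 | step 16 | (7R,8S,9R)-2,3,3',4-tetramethoxy-7,8-dimethyl-4'-oxo-6,7,8,9-tetrahydrospiro[benzo[7]annulene-5,1'-cyclohex[2]en]-9-yl benzoate | COC1=CC2(CCC1=O)C[C@@H](C)[C@H](C)[C@@H](OC(=O)c1ccccc1)c1cc(OC)c(OC)c(OC)c12
F8 | step 16 | (7R,8S,9R)-5'-hydroxy-2,3,3',4-tetramethoxy-7,8-dimethyl-4'-oxo-6,7,8,9-tetrahydrospiro[benzo[7]annulene-5,1'-cyclohex[2]en]-9-yl benzoate | COC1=CC2(CC(O)C1=O)C[C@@H](C)[C@H](C)[C@@H](OC(=O)c1ccccc1)c1cc(OC)c(OC)c(OC)c12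
F9 | step 16 | (7R,8S,9R)-5'-hydroxy-2,3,3',4-tetramethoxy-7,8-dimethyl-4'-oxo-6,7,8,9-tetrahydrospiro[benzo[7]annulene-5,1'-cyclohexa[2,5]dien]-9-yl benzoate | COC1=CC2(C=C(O)C1=O)C[C@@H](C)[C@H](C)[C@@H](OC(=O)c1ccccc1)c1cc(OC)c(OC)c(OC)c12
F10 | step 11 | (7R,8S,9S)-5-[(tert-butyldimethylsilyloxy)methyl]-2,3,4-trimethoxy-7,8-dimethyl-6,7,8,9-tetrahydro-5H-benzo[7]annulen-9-ol | CC(C)(C)[Si](C)(C)OCC1C[C@@H](C)[C@H](C)[C@H](O)c2cc(OC)c(OC)c(OC)c12
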